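**Plan**

- Retrosynthesis: the tiglate C–O and acetate C–O bonds are cut first and the formyl group is traced back to a carboxyl group. The C3–O bond is then cut back to a C3–H bond by way of a lactone joining the carboxyl oxygen to C3. The acrylic acid comes from the methyl of an isopropenyl group, and the O1–C2 and C3–C3a bonds are cut to a bromophenol and isoprene.
- Forward: the dihydrofuran ring is made first by palladium heteroannulation and the side-chain methyl is oxidised to the acid. The lactone ring is then closed anodically onto C3 and reopened as a Weinreb amide. Acetylation, ketone reduction, tigloylation and amide-to-aldehyde reduction finish the synthesis.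
- Enabling feature: the side-chain carbonyl carbon is linked through the vinyl carbon and C2 to C3, and the side chain occupies one face of the dihydrofuran ring. At the acid level a carboxyl oxygen can reach only the C3 hydrogen on that face. Bonding it to C3 gives a five-membered lactone (O, C=O, vinyl C, C2, C3) that can be fused to the dihydrofuran only cis, which is the cis C2/C3 relation of the target.
- Stereochemistry: C2 comes from the chiral ligand in the heteroannulation, and C3 is relayed from C2 through the cis ring fusion. The carbinol centre (R) comes from transfer hydrogenation with RuCl[(R,R)-TsDPEN](p-cymene), and the E alkene arrives with tiglic acid.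

Key step: step 4

Assumption: in step 1 the enantiomer of the chiral phosphine is the one that leads to the 2R product (the tremetone series); C2 is R up to compound 6 and becomes S by descriptor only, once C3 carries oxygen.

Step 1
Reactants: 1 3'-bromo-4'-hydroxyacetophenone; 2 isoprene
Product: 3 (R)-tremetone (1-[(2R)-2-(prop-1-en-2-yl)-2,3-dihydro-1-benzofuran-5-yl]ethan-1-one)
Conditions: Pd2(dba)3 (5 mol%), chiral sulfinamide monophosphine of the TY-Phos type (20 mol%), NaOPh (2 equiv), isoprene (excess), CH2Cl2, 40 °C
Reagents that add atoms: none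
Why: Larock-type heteroannulation run as an asymmetric Heck/Tsuji–Trost cascade, a known reaction of o-bromophenols with 1,3-dienes: the arylpalladium species adds to the unsubstituted vinyl terminus of isoprene, the phenoxide closes the dihydrofuran on the adjacent π-allyl carbon, and the ligand on palladium decides the face of that C–O bond formation and so sets C2 as R.

Step 2
Reactants: 3 (R)-tremetone
Product: 5 2-[(2R)-5-acetyl-2,3-dihydro-1-benzofuran-2-yl]prop-2-enal, via allylic alcohol 4 (not isolated)
Conditions: SeO2 (0.5 equiv), tBuOOH (2 equiv), CH2Cl2, rt; filtration; then MnO2 (excess), CH2Cl2, rt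
Reagents that add atoms: selenium dioxide, O=[Se]=O (delivers the oxygen; regenerated by tert-butyl hydroperoxide, CC(C)(C)OO)
Why: Selenium dioxide allylic oxidation (ene reaction then [2,3]-sigmatropic shift) takes a methyl hydrogen in preference to the methine C2–H, as is usual for isopropenyl groups, leaves the aryl ketone and C2 untouched at room temperature, and MnO2 then brings alcohol 4 and any aldehyde already formed to the single enal 5.

Step 3
Reactants: 5 2-[(2R)-5-acetyl-2,3-dihydro-1-benzofuran-2-yl]prop-2-enal
Product: 6 2-[(2R)-5-acetyl-2,3-dihydro-1-benzofuran-2-yl]prop-2-enoic acid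
Conditions: NaClO2, NaH2PO4, 2-methyl-2-butene, tBuOH/H2O, 0 °C to rt
Reagents that add atoms: sodium chlorite, [Na+].[O-]Cl=O
Why: Pinnick oxidation converts the enal into the acid without touching the alkene (hypochlorite is scavenged by 2-methyl-2-butene), the ketone or the C2 centre.

Step 4
Reactants: 6 2-[(2R)-5-acetyl-2,3-dihydro-1-benzofuran-2-yl]prop-2-enoic acid
Product: 7 (3aS,8bS)-7-acetyl-3-methylidene-3a,8b-dihydrofuro[3,2-b][1]benzofuran-2(3H)-one (cis-fused α-methylene-γ-butyrolactone on C2–C3 of 5-acetyl-2,3-dihydrobenzofuran; lactone oxygen on C3)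
Conditions: graphite anode, Pt cathode, undivided cell, constant current (about 5 mA cm−2, 2.2–2.5 F mol−1), nBu4NBF4 (0.1 M), 2,6-lutidine (0.5 equiv), CH2Cl2/(CF3)2CHOH 4:1, 0.03 M in 6, rt
Reagents that add atoms: none
Why: Proposed new method: the carboxylate of 6 is discharged at graphite to an alkenoyloxy radical, which loses CO2 only slowly because a vinyl radical would result, and so has time to take the C3 hydrogen on its own face by 1,5-hydrogen transfer through a six-membered transition state; a second anodic electron transfer turns the benzylic radical into a cation that O1 stabilises through C7a and C3a, the carboxylate oxygen closes onto it, and protons are reduced to H2 at platinum. The closest known reaction type is the anodic dehydrogenative lactonisation of benzylic C–H bonds by a neighbouring carboxylic acid (2-alkylbenzoic acids to phthalides); an alkenoic acid as the relay group is new. The lactone ring closes in the 5-exo-trig mode with respect to the C3–C3a bond of the cation. C3 is the only new stereocentre and is dictated by C2, because two fused five-membered rings can only be joined cis, so the new C3–O bond lies on the face of the C2 substituent. The step needs site selectivity for C3–H over the allylic C2–H and over decarboxylation; this is secured by the three-atom reach of the carboxyl group (C2–H would need a five-membered transition state), by the absence of any other benzylic hydrogen (the C5 substituent is an acetyl group) and by ring closure being faster than loss of the C2 proton to a benzofuran.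

Step 5
Reactants: 7 cis-fused α-methylene lactone; 8 N,O-dimethylhydroxylamine hydrochloride
Product: 9 2-[(2S,3S)-5-acetyl-3-hydroxy-2,3-dihydro-1-benzofuran-2-yl]-N-methoxy-N-methylprop-2-enamide
Conditions: AlMe3 (3 equiv), 8 (3 equiv), CH2Cl2, 0 °C; then 7, 0 °C to rt; aq. KNaC4H4O6 (potassium sodium tartrate) work-up
Reagents that add atoms: none
Why: Weinreb aminolysis of a lactone by the aluminium amide made from AlMe3 and 8 breaks the acyl C–O bond, so C3 keeps its configuration and the cis hydroxyl is set free; the aluminium-bound amide should attack the carbonyl in preference to the methylene, and the aryl ketone is at most reversibly complexed.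

Step 6
Reactants: 9 hydroxy Weinreb amide
Product: 10 (2S,3S)-5-acetyl-2-{3-[methoxy(methyl)amino]-3-oxoprop-1-en-2-yl}-2,3-dihydro-1-benzofuran-3-yl acetate
Conditions: Ac2O, pyridine, DMAP (cat.), CH2Cl2, 0 °C, directly after work-up of step 5
Reagents that add atoms: acetic anhydride, CC(=O)OC(C)=O
Why: DMAP-catalysed acetylation of the secondary benzylic alcohol leaves the C3–O bond intact (retention) and, done without delay, removes the hydroxyl that could otherwise displace the hydroxylamine and re-form the lactone.

Step 7
Reactants: 10 keto acetate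
Product: 11 (2S,3S)-5-[(1R)-1-hydroxyethyl]-2-{3-[methoxy(methyl)amino]-3-oxoprop-1-en-2-yl}-2,3-dihydro-1-benzofuran-3-yl acetate
Conditions: RuCl[(R,R)-TsDPEN](p-cymene) (1 mol%), HCO2H/Et3N (5:2), CH2Cl2, rt
Reagents that add atoms: none
Why: Noyori asymmetric transfer hydrogenation of the aryl methyl ketone: under catalyst control the (R,R)-TsDPEN ruthenium hydride delivers hydride to the Si face of the carbonyl, giving the (R)-carbinol as for other acetophenones, while the amide, the acetate and the 1,1-disubstituted alkene are not reduced.

Step 8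
Reactants: 11 (R)-carbinol; 12 tiglic acid
Product: 13 (1R)-1-[(2S,3S)-3-acetoxy-2-{3-[methoxy(methyl)amino]-3-oxoprop-1-en-2-yl}-2,3-dihydro-1-benzofuran-5-yl]ethyl (2E)-2-methylbut-2-enoate
Conditions: DCC, DMAP (cat.), CH2Cl2, 0 °C to rt
Reagents that add atoms: none
Why: Steglich esterification acylates the carbinol oxygen, so the (R) centre is retained, and tiglic acid supplies the E double bond, the more stable isomer, which should not isomerise under DMAP.

Step 9
Reactants: 13 tiglate Weinreb amide
Product: 14 (1R)-1-[(2S,3S)-3-acetoxy-2-(3-oxoprop-1-en-2-yl)-2,3-dihydro-1-benzofuran-5-yl]ethyl (2E)-2-methylbut-2-enoate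
Conditions: Cp2Zr(H)Cl (1.5 equiv), THF, rt, 10–20 min; silica gel work-up
Reagents that add atoms: none
Why: Reduction of a tertiary (Weinreb) amide to the aldehyde with Cp2Zr(H)Cl stops at a zirconium-bound hemiaminal that collapses only on work-up, is known to spare esters and to give enals from unsaturated amides, and touches no stereocentre.

**Compound list**

1 | 3'-bromo-4'-hydroxyacetophenone | CC(=O)c1ccc(O)c(Br)c1 | starting material
2 | isoprene | C=CC(C)=C | starting material
3 | (R)-tremetone, 1-[(2R)-2-(prop-1-en-2-yl)-2,3-dihydro-1-benzofuran-5-yl]ethan-1-one | C=C(C)[C@@H]1Oc2ccc(C(C)=O)cc2C1 | intermediate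
4 | 1-[(2R)-2-(3-hydroxyprop-1-en-2-yl)-2,3-dihydro-1-benzofuran-5-yl]ethan-1-one (allylic alcohol, not isolated) | C=C(CO)[C@@H]1Oc2ccc(C(C)=O)cc2C1 | intermediate
5 | 2-[(2R)-5-acetyl-2,3-dihydro-1-benzofuran-2-yl]prop-2-enal | C=C(C=O)[C@@H]1Oc2ccc(C(C)=O)cc2C1 | intermediate
6 | 2-[(2R)-5-acetyl-2,3-dihydro-1-benzofuran-2-yl]prop-2-enoic acid | C=C(C(=O)O)[C@@H]1Oc2ccc(C(C)=O)cc2C1 | intermediate
7 | (3aS,8bS)-7-acetyl-3-methylidene-3a,8b-dihydrofuro[3,2-b][1]benzofuran-2(3H)-one (cis-fused α-methylene-γ-butyrolactone on C2–C3 of 5-acetyl-2,3-dihydrobenzofuran) | C=C1C(=O)O[C@H]2c3cc(C(C)=O)ccc3O[C@H]21 | intermediate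
8 | N,O-dimethylhydroxylamine hydrochloride | CNOC.Cl | starting material
9 | 2-[(2S,3S)-5-acetyl-3-hydroxy-2,3-dihydro-1-benzofuran-2-yl]-N-methoxy-N-methylprop-2-enamide | C=C(C(=O)N(C)OC)[C@@H]1Oc2ccc(C(C)=O)cc2[C@@H]1O | intermediate
10 | (2S,3S)-5-acetyl-2-{3-[methoxy(methyl)amino]-3-oxoprop-1-en-2-yl}-2,3-dihydro-1-benzofuran-3-yl acetate | C=C(C(=O)N(C)OC)[C@@H]1Oc2ccc(C(C)=O)cc2[C@@H]1OC(C)=O | intermediate
11 | (2S,3S)-5-[(1R)-1-hydroxyethyl]-2-{3-[methoxy(methyl)amino]-3-oxoprop-1-en-2-yl}-2,3-dihydro-1-benzofuran-3-yl acetate | C=C(C(=O)N(C)OC)[C@@H]1Oc2ccc([C@@H](C)O)cc2[C@@H]1OC(C)=O | intermediate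
12 | tiglic acid, (2E)-2-methylbut-2-enoic acid | C/C=C(\C)C(=O)O | starting material
13 | (1R)-1-[(2S,3S)-3-acetoxy-2-{3-[methoxy(methyl)amino]-3-oxoprop-1-en-2-yl}-2,3-dihydro-1-benzofuran-5-yl]ethyl (2E)-2-methylbut-2-enoate | C=C(C(=O)N(C)OC)[C@@H]1Oc2ccc([C@@H](C)OC(=O)/C(C)=C/C)cc2[C@@H]1OC(C)=O | intermediate
14 | (1R)-1-[(2S,3S)-3-acetoxy-2-(3-oxoprop-1-en-2-yl)-2,3-dihydro-1-benzofuran-5-yl]ethyl (2E)-2-methylbut-2-enoate | C=C(C=O)[C@@H]1Oc2ccc([C@@H](C)OC(=O)/C(C)=C/C)cc2[C@@H]1OC(C)=O | target

Total step count: 9. Longest linear sequence: 9 steps (1 to 14).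

**Steps most likely to fail**

Step 4 (anodic lactonisation). The electrolysis may be diverted by Kolbe-type loss of CO2, by radical oligomerisation through the acrylate, or by loss of the C2 proton from the C3 cation with aromatisation to the benzofuran. The fallback replaces electron transfer at the electrode by bromine-atom abstraction, a known hypervalent-iodine/bromide benzylic lactonisation of 4-arylbutanoic acids. Setting out from acid 6, PhI(OAc)2 and KBr in CH2Cl2 at rt generate bromine radicals that remove the weakest C–H bond, the benzylic C3–H. The resulting 3-bromo acid F1 (either C3 epimer) is not isolated: its benzylic C–Br bond ionises with help from O1 and the neighbouring carboxyl group displaces bromide, again necessarily cis. The route is rejoined at lactone 7. Site selectivity then rests on bond strength and no longer on the reach of the carboxyl group.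

Step 5 (lactone opening). The hydroxylamine may add in conjugate fashion to the exocyclic methylene (with possible loss of the O1 aryloxide from the enolate so formed), or 9 may close back to 7 before it is acetylated. The fallback masks the methylene. From 7, thiophenol with catalytic Et3N in CH2Cl2 should give the phenylthiomethyl lactone F2 by thia-Michael addition, the enolate being protonated by the thiol. Aminolysis with AlMe3 and 8 as in step 5 then gives the hydroxy amide F3, and acetylation the acetate F4. Oxidation with mCPBA at −78 °C gives the sulfoxide F5, and syn-elimination of benzenesulfenic acid in toluene at about 100 °C restores the methylene. The route is rejoined at acetate 10.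

Step 9 (amide to aldehyde). Hydride may be transferred from zirconium to the acetate or the tiglate, the acrylamide may be hydrozirconated, or the electron-rich benzylic tiglate may ionise at the Lewis-acidic metal. The fallback changes the order of events so that the last bond made is the ester. From alcohol 11, Cp2Zr(H)Cl (one further equivalent is consumed by the hydroxyl) in THF should reduce the amide to the hydroxy enal F6 while the acetate is the only ester present. Steglich esterification of F6 with tiglic acid 12 (DCC, DMAP, CH2Cl2) then gives the target 14.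

**Further compounds**

F1 | step 4 | 2-[(2S)-5-acetyl-3-bromo-2,3-dihydro-1-benzofuran-2-yl]prop-2-enoic acid (C3 epimers) | C=C(C(=O)O)[C@@H]1Oc2ccc(C(C)=O)cc2C1Br
F2 | step 5 | thiophenol adduct of 7: lactone 7 with CH2SPh in place of the exocyclic methylene (α-carbon epimers) | O=C1O[C@H]2c3cc(C(C)=O)ccc3O[C@H]2C1CSc1ccccc1
F3 | step 5 | 2-[(2S,3S)-5-acetyl-3-hydroxy-2,3-dihydro-1-benzofuran-2-yl]-N-methoxy-N-methyl-3-(phenylsulfanyl)propanamide (α-carbon epimers) | CON(C)C(=O)C(CSc1ccccc1)[C@@H]1Oc2ccc(C(C)=O)cc2[C@@H]1O
F4 | step 5 | (2S,3S)-5-acetyl-2-{1-[methoxy(methyl)amino]-1-oxo-3-(phenylsulfanyl)propan-2-yl}-2,3-dihydro-1-benzofuran-3-yl acetate (α-carbon epimers) | CON(C)C(=O)C(CSc1ccccc1)[C@@H]1Oc2ccc(C(C)=O)cc2[C@@H]1OC(C)=O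
F5 | step 5 | (2S,3S)-5-acetyl-2-{1-[methoxy(methyl)amino]-1-oxo-3-(phenylsulfinyl)propan-2-yl}-2,3-dihydro-1-benzofuran-3-yl acetate (epimers at the α-carbon and at sulfur) | CON(C)C(=O)C(CS(=O)c1ccccc1)[C@@H]1Oc2ccc(C(C)=O)cc2[C@@H]1OC(C)=O
F6 | step 9 | (2S,3S)-5-[(1R)-1-hydroxyethyl]-2-(3-oxoprop-1-en-2-yl)-2,3-dihydro-1-benzofuran-3-yl acetate | C=C(C=O)[C@@H]1Oc2ccc([C@@H](C)O)cc2[C@@H]1OC(C)=O
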